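**Retrosynthetic overview**
1. The side-chain alcohol comes last, by Markovnikov hydration of the isobutenyl analogue (CH=CMe2 → CH2CMe2OH).
2. Ring B is formed second, by a formal [3+3] of 4-hydroxy-1-methyl-2-quinolone with a ring-A block. A tertiary allylic alcohol on that block gives the C-c–C-3'' bond and a C-b carbinol gives the C-b–O bond.
3. Ring A is formed first. The quinolone 4-OH opens the C2–C3 bond of a vinylcyclopropane under anodic oxidation and makes the O–CMe2 bond. The ten aliphatic carbons of the target are a seco-chrysanthemyl (lavandulyl) unit.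
4. The cyclopropane precursor comes from C-acylation of the same quinolone with (1S,3S)-chrysanthemic acid. C1 of the acid becomes C-a, and C-c and then C-b are set from it.

Labels: C-a is the ring-fusion CH next to CMe2. C-b is the ring-fusion O–CH. C-c is the CH that carries the side chain. The target has C-a R, C-b S, C-c R (H-a/H-b cis, H-a/H-c trans).

Assumption: (1S,3S)-(−)-trans-chrysanthemic acid 1, the unwanted enantiomer from the industrial resolution of the pyrethroid acid, is bought as such. The natural (1R,3R) acid would give the mirror image of the target.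

**Step 1**
Reactants: 1 (1S,3S)-(−)-trans-chrysanthemic acid; 2 4-hydroxy-1-methylquinolin-2(1H)-one
Product: 4 3-[(1S,3S)-2,2-dimethyl-3-(2-methylprop-1-enyl)cyclopropane-1-carbonyl]-4-hydroxy-1-methylquinolin-2(1H)-one, via enol ester 3 (not isolated)
Conditions: DCC (1.1 equiv), DMAP (1.3 equiv), toluene, rt, 2 h, then 80 °C, 6 h
Reagents that add atoms: none
Why: Steglich activation O-acylates the acidic enol and DMAP then relays the acyl group from O to C-3 (Fries-type O→C acyl migration, the standard entry to 3-acyl-4-hydroxy-pyrones, -coumarins and -quinolones), the H-bond-chelated tricarbonyl being the thermodynamic sink; no stereocentre is formed, and C1/C3 cannot epimerise because neither a cyclopropylidene ketene nor a cyclopropyl enolate forms under these conditions.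

**Step 2**
Reactants: 4 3-chrysanthemoyl-4-hydroxyquinolone
Product: 6 (3R,4S)-4-hydroxy-3-[(1E)-3-hydroxy-3-methylbut-1-enyl]-2,2,6-trimethyl-2,3,4,6-tetrahydro-5H-pyrano[3,2-c]quinolin-5-one, via pyranoquinolinedione 5 (not isolated)
Conditions: graphite(+)/Pt(−), undivided cell, 4 mA cm⁻², 2.4 F mol⁻¹, Mg(ClO4)2 (1.2 equiv), nBu4NBF4 (0.1 M), MeCN–HFIP 9:1, H2O (10 equiv), 0 °C; then MeOH, CeCl3·7H2O, NaBH4, −20 °C
Reagents that add atoms: water (O)
Why: Proposed new method: anodic 1,5-oxy-hydroxylative ring opening of a vinylcyclopropane by an enol O–H, in which one-electron oxidation takes an electron from the isobutenyl/Walsh HOMO (the acyl group and Mg2+ make the quinolone harder to oxidise) and C2–C3 becomes a one-electron bond with the charge on C2 (a tert-alkyl centre is far easier to ionise than acyl-bearing C1, so C1–C2 and C1–C3 stay intact); Mg2+ chelation of the ketone and lactam carbonyls turns the 4-OH, not the lactam oxygen, towards C2, so 6-exo attack closes the angular pyran ring A and leaves an allyl radical that is oxidised at once to the allyl cation and trapped by water at its tertiary end as E-allylic alcohol 5, which lacks the vinylcyclopropane and is harder to oxidise than 4, while protons go to H2 at Pt; C1 is a spectator and becomes C-a with its configuration intact (C3 is planarised), and the Luche 1,2-reduction in the same pot removes the epimerisable β,γ-unsaturated ketone (hydride anti to the C-a side chain, mainly the cis-carbinol, both C-b epimers being usable in step 3); the closest known reaction types are capture of vinyl- and arylcyclopropane radical cations by alcohols at the most substituted ring carbon under photoinduced electron transfer and the anodic 1,3-difunctionalisation of arylcyclopropanes.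

**Step 3**
Reactants: 6 ring-A diol; 2 4-hydroxy-1-methylquinolin-2(1H)-one
Product: 8 isobutenyl bis-pyranoquinolone (target skeleton with CH=CMe2 on C-c; C-a R; C-b S; C-c R), via C-allylated carbinol 7 (not isolated)
Conditions: 2 (1.1 equiv), TsOH·H2O (10 mol %), HFIP–CH2Cl2 1:4, 0 °C, 2 h, then 40 °C
Reagents that add atoms: none
Why: In this acid/HFIP dehydrative SN1 allylation followed by cycloetherification the tertiary allylic alcohol ionises first and C-3 of 2 attacks the less hindered secondary terminus C-c anti to the CMe2–O group in the H-a-inside (Felkin/A1,3) conformer, which sets C-c (R, H-a/H-c anti) and regenerates the trisubstituted alkene; on warming the C-b carbinol ionises to the vinylogous oxocarbenium ion, which the now C-3-blocked enol OH can reach only from the face of its own tether, so ring B closes cis-fused and C-b becomes S whichever epimer of 6 was used.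

**Step 4**
Reactants: 8 isobutenyl bis-pyranoquinolone
Product: 9 target CNP0202276.1
Conditions: Co(acac)2 (15 mol %), PhSiH3 (3 equiv), O2 (1 atm), THF, rt; aq. work-up
Reagents that add atoms: dioxygen (O=O)
Why: Mukaiyama hydration (cobalt-hydride hydrogen-atom transfer to the only alkene gives the tertiary radical, which is trapped by O2 and reduced to the alcohol) is Markovnikov-selective and neutral, so the acid-labile C-b aryl ether and the three stereocentres are untouched and no new stereocentre is formed.

**Compound list**
1 | (1S,3S)-(−)-trans-chrysanthemic acid | CC(C)=C[C@H]1[C@H](C(O)=O)C1(C)C | starting material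
2 | 4-hydroxy-1-methylquinolin-2(1H)-one | Cn1c(=O)cc(O)c2ccccc12 | starting material
3 | 1-methyl-2-oxo-1,2-dihydroquinolin-4-yl (1S,3S)-chrysanthemate (enol ester) | CC(C)=C[C@H]1[C@H](C(=O)Oc2cc(=O)n(C)c3ccccc23)C1(C)C | intermediate (not isolated)
4 | 3-[(1S,3S)-2,2-dimethyl-3-(2-methylprop-1-enyl)cyclopropane-1-carbonyl]-4-hydroxy-1-methylquinolin-2(1H)-one | CC(C)=C[C@H]1[C@H](C(=O)c2c(O)c3ccccc3n(C)c2=O)C1(C)C | intermediate
5 | (3S)-3-[(1E)-3-hydroxy-3-methylbut-1-enyl]-2,2,6-trimethyl-2,3-dihydro-4H-pyrano[3,2-c]quinoline-4,5(6H)-dione | Cn1c(=O)c2c(c3ccccc31)OC(C)(C)[C@H](/C=C/C(C)(C)O)C2=O | intermediate (not isolated)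
6 | (3R,4S)-4-hydroxy-3-[(1E)-3-hydroxy-3-methylbut-1-enyl]-2,2,6-trimethyl-2,3,4,6-tetrahydro-5H-pyrano[3,2-c]quinolin-5-one (3,4-cis, major epimer) | Cn1c(=O)c2c(c3ccccc31)OC(C)(C)[C@H](/C=C/C(C)(C)O)[C@@H]2O | intermediate
7 | (3R,4S)-4-hydroxy-3-[(1R)-1-(4-hydroxy-1-methyl-2-oxo-1,2-dihydroquinolin-3-yl)-3-methylbut-2-enyl]-2,2,6-trimethyl-2,3,4,6-tetrahydro-5H-pyrano[3,2-c]quinolin-5-one | Cn1c(=O)c2c(c3ccccc31)OC(C)(C)[C@H]([C@@H](C=C(C)C)c1c(O)c3ccccc3n(C)c1=O)[C@@H]2O | intermediate (not isolated)
8 | isobutenyl bis-pyranoquinolone, cis-fused rings A/B, C-a R, C-b S, C-c R, 2-methylprop-1-enyl on C-c | Cn1c(=O)c2c(c3ccccc31)OC(C)(C)[C@H]1[C@@H]2Oc2c(c(=O)n(C)c3ccccc23)[C@@H]1C=C(C)C | intermediate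
9 | CNP0202276.1, C-a R, C-b S, C-c R, 2-hydroxy-2-methylpropyl on C-c | Cn1c(=O)c2c(c3ccccc31)OC(C)(C)[C@H]1[C@@H]2Oc2c(c(=O)n(C)c3ccccc23)[C@@H]1CC(C)(C)O | target

**Total step count:** 4 (four isolations; steps 1–3 each telescope one non-isolated intermediate).
**Longest linear sequence:** 4 (1 → 4 → 6 → 8 → 9).

**Three steps most likely to fail**

1. **Step 2 (the proposed new step).**
   - It can fail if the quinolone is oxidised instead of the vinylcyclopropane. It can also fail by closure through the lactam oxygen (linear pyrano[2,3-b] isomer), or if water attacks C2 before the enol does.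
   - The fallback uses known chemistry, sets out from 4 and comes back at 5. The isobutenyl double bond, the only electron-rich alkene, is epoxidised with buffered mCPBA (CH2Cl2, 0 °C) to the side-chain epoxide F1. BF3·OEt2 (CH2Cl2, −78 °C) then ionises the C–O bond at the cyclopropyl-substituted carbon.
   - The cyclopropylcarbinyl cation opens in the established cyclopropylcarbinyl→homoallyl (Julia-type) sense towards tertiary C2, which the 4-OH captures. The epoxide oxygen stays on as the tertiary allylic alcohol. Compound 5 is then reduced to 6 as in step 2.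

2. **Step 3.**
   - It can fail by attack at the tertiary allyl terminus, by low diastereoselectivity at C-c, by E1 loss of H-a to a chromene, or by closure of the new enol OH onto the isobutenyl group.
   - The fallback sets out from 6 (pure 3,4-cis epimer) and comes back at 8. It makes the C-b–O bond first and the C–C bond intramolecularly. NaH (1.05 equiv) and commercial 4-chloro-1-methylquinolin-2(1H)-one (DMF, 0 → 50 °C) O-arylate the secondary alkoxide by SNAr with retention at C-b, giving the cis aryl ether F2.
   - Catalytic TsOH in HFIP–CH2Cl2 then ionises the tertiary allylic alcohol. The tethered quinolone C-3 closes the six-membered ring B at C-c (intramolecular dehydrative Friedel–Crafts allylation), so regiochemistry and the cis fusion are enforced by the tether.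

3. **Step 1.**
   - The O→C acyl migration may stall at enol ester 3, because the acyl carbon is flanked by the gem-dimethyl group.
   - The fallback sets out from 1 and comes back at 4. It makes the C-3–acyl bond with a carbanion. Acid 1 is coupled with N,O-dimethylhydroxylamine hydrochloride (EDC, iPr2NEt, CH2Cl2) to the Weinreb amide F3.
   - Commercial 4-methoxy-1-methylquinolin-2(1H)-one is lithiated at C-3 (n-BuLi, THF, −78 °C) to 3-lithio-4-methoxy-1-methylquinolin-2(1H)-one F4. This adds to F3 to give the 4-methoxy ketone F5.
   - The doubly activated vinylogous ester of F5 is cleaved by addition–elimination (LiOH, THF–H2O, rt, then acidification) to 4.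

**Further compounds**
F1 | step 2 | 3-{(1S,3S)-3-(3,3-dimethyloxiran-2-yl)-2,2-dimethylcyclopropane-1-carbonyl}-4-hydroxy-1-methylquinolin-2(1H)-one (side-chain epoxide, epimers at the oxirane CH) | CC1(C)OC1[C@H]1[C@H](C(=O)c2c(O)c3ccccc3n(C)c2=O)C1(C)C
F2 | step 3 | (3R,4S)-3-[(1E)-3-hydroxy-3-methylbut-1-enyl]-2,2,6-trimethyl-4-[(1-methyl-2-oxo-1,2-dihydroquinolin-4-yl)oxy]-2,3,4,6-tetrahydro-5H-pyrano[3,2-c]quinolin-5-one (cis aryl ether) | Cn1c(=O)c2c(c3ccccc31)OC(C)(C)[C@H](/C=C/C(C)(C)O)[C@@H]2Oc1cc(=O)n(C)c2ccccc12
F3 | step 1 | (1S,3S)-N-methoxy-N,2,2-trimethyl-3-(2-methylprop-1-enyl)cyclopropane-1-carboxamide (Weinreb amide) | CC(C)=C[C@H]1[C@H](C(=O)N(C)OC)C1(C)C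
F4 | step 1 | 3-lithio-4-methoxy-1-methylquinolin-2(1H)-one | [Li]c1c(OC)c2ccccc2n(C)c1=O
F5 | step 1 | 3-[(1S,3S)-2,2-dimethyl-3-(2-methylprop-1-enyl)cyclopropane-1-carbonyl]-4-methoxy-1-methylquinolin-2(1H)-one (4-methoxy ketone) | CC(C)=C[C@H]1[C@H](C(=O)c2c(OC)c3ccccc3n(C)c2=O)C1(C)C
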